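## The problem

Flavonoid numbering is used: ring A (C4a, C5–C8, C8a), ring C (O1, C2, C3, C4), ring B (C1'–C6') and the dimethyldihydropyran ring D fused to ring B.

- **Ring connections.** The target is a (2S)-flavanone. Ring B is attached to ring C only through C2–C1', and ring D shares the C4'–C5' edge of ring B, with its oxygen on C4'.
- **Ring B regiochemistry.** Ring B is a 1,3,4,5-tetrasubstituted benzene: C1' carries C2, C3' a prenyl group, C4' the ether oxygen and C5' the ring D methylene. Placing these by substitution on a phenol is the regiochemical weak point of a classical flavanone synthesis.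
- **Ring A.** Ring A carries a free 7-OH and a prenyl group at C8, between O1 and O7, the most crowded position of a resorcinol.
- **Stereocenter.** C2 is the only stereocenter and no other element of the molecule can direct it, so a chiral reagent or catalyst must set it. It is lost by retro-oxa-Michael opening to the 2'-hydroxychalcone whenever base meets the flavanone.
- **Sensitive groups.** The two trisubstituted prenyl alkenes rule out hydrogenation and strong electrophiles. The O7/C8 o-prenylphenol closes to a chroman in hot acid, so the phenol stays masked until the end and is freed under conditions that are neither basic nor strongly acidic.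
- **Enabling feature.** C1' lies para to the ring D oxygen on C4', and C2' and C6' carry only hydrogen. C2'–C3'–C4'–C5' can therefore be read as a 2-oxygenated 1,3-diene that already holds ring D and the prenyl group, and C1'–C6' as a two-carbon unit on C2 of a chromone.

## Retrosynthesis

**O7–Si.** The target 23 is traced back to its 7-O-silyl ether 22. A silyl group comes off with buffered fluoride, which touches neither C2 nor the o-prenylphenol, whereas an acetal or benzyl ether would need acid or hydrogen. The forward step must only avoid base.

**C2–H and C3–H.** Flavanone 22 is traced back to flavone 21 by removing the hydrogens at C2 and C3. Cutting C2–C1' or O1–C2 instead would force the stereocenter to be carried through the assembly of the rings. Flavone 21 is flat, achiral and stable to oxidants, acid and heat. The forward reaction, a copper hydride conjugate reduction with a chiral bisphosphine, must add hydride to the Re face of C2 and must not touch the prenyl groups.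

**C5'–C6' and C2'–C1' (ring B).** Flavone 21 is traced back through the 1,4-cyclohexadiene 20 to the dihydropyranyl diene 10 and the 2-ethynylchromone 19. The neighbouring cuts (C2–C1' biaryl-type coupling, or a chalcone route) all need a finished ring B, that is, a phenol that has been alkylated regioselectively three times. In the chosen cut ring D, the C3' prenyl group and the para relation of C1' to oxygen come with the diene, and ring A and ring C come complete with the alkyne. The forward reaction needs one selectivity only, the orientation of the diene on the alkyne, followed by loss of two hydrogens from 20.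

**The alkyne carbon of 19.** Alkyne 19 is traced back to aldehyde 18 by a one-carbon homologation, and 18 to ester 17 and phenol 16. Building the chromone around a preformed alkyne would risk competing cyclisation onto the triple bond, so the alkyne is made last on the finished chromone. The forward steps are silylation, partial reduction of an activated ester and a low-temperature Colvin homologation that the aryl silyl ether survives.

**O1–C2 and C3–C(oxalyl) of ring C; the C8 prenyl group.** Ester 16 is traced back through diketo ester 15 to acetophenone 13 and diethyl oxalate 14, and 13 to 2,4-dihydroxyacetophenone 11 and prenyl bromide 12. The oxalate route gives a C2 substituent at the oxidation level needed for the alkyne. Prenylation is placed first because C3 of 11, between the two oxygens, is then the most nucleophilic carbon. The cyclodehydration must be mild enough to spare the prenyl group next to the free 7-OH.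

**C3'–C4' of the diene.** Diene 10 is traced back to the ketene acetal phosphate 4 and the alkenyl bromide 7, coupled through alkenyllithium 8 and alkenylzinc chloride 9. Cutting here gives two small achiral pieces and fixes the position of both double bonds. An elimination route to the diene would leave the regiochemistry of the enol ether open. The coupling must tolerate the skipped diene and deliver an acid-sensitive enol ether.

**The two diene halves.** Phosphate 4 comes from lactone 3, and 3 from methyl 5-oxohexanoate 1 through hydroxy ester 2. Bromide 7 comes from 2,3-dibromopropene 5 and the alkenyl Grignard reagent 6. Both sequences use commodity chemicals and one C–C bond formation each.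

## Roads not taken

**Alternative 1: benzannulation of ring A around a preset C2.**
- Cut: C7–C8, C4a–C8a and C6–C7, so that ring A and ring C form together.
- Forward key step: irradiation of the diazo ketone A2 causes a Wolff rearrangement to a vinylketene. This adds across the tethered alkynyl ether (closing ring C), the cyclobutenone opens, and a 6π closure and tautomerisation give the flavan-4-ol silyl ether A1.
- Merits: the 7-OH (from the ketene carbonyl) and the C8 prenyl group (from the alkyne) arrive in fixed positions. C2 is set beforehand on an acyclic carbinol by standard asymmetric carbonyl chemistry and is not epimerisable in A1. In this respect the route is better than the chosen plan, which relies on a late catalyst-controlled reduction of a hindered flavone.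
- Weak points: A2 combines an alkynyl ether of a secondary benzylic alcohol (prone to thermal loss of ketene), an α-diazo-β-silyloxy ketone and a vinyl ketone. The ketene intermediates are generated next to two trisubstituted alkenes, and ketene–alkene addition to the prenyl group on the alkyne can compete. After the cascade, C4 must be desilylated and oxidised beside a free electron-rich phenol. Ring B with ring D must still be made by phenol chemistry, so the harder regiochemical problem remains.
- Comparison: the chosen plan offers stable, storable partners, a shorter convergent sequence and a ring B whose substitution pattern is set by the cycloaddition. Its price is the late asymmetric reduction.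

**Alternative 2: vinylogous aldol and cyclisation on a dihydro ring A.**
- Cut: C2–C3 and O1–C8a, with ring A at the 5,6-dihydro level.
- Forward key step: the bis-silyl dienol ether A5 adds to the ring B aldehyde A4 under Ti(OiPr)4 and BINOL, and acid closes O1 onto C8a with loss of silanol to give the dihydroflavanone A3.
- Merits: C2 is set in the C–C bond-forming step by a well-studied catalyst system for aromatic aldehydes. The C8 prenyl group is placed by C-alkylation of a cyclic 1,3-dione, which is more reliable than the direct prenylation of a resorcinol used in the chosen plan.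
- Weak points: A3 must finally be dehydrogenated across C5–C6 to give the phenol. The usual dehydrogenating agents convert flavanones to flavones at C2–C3 and attack benzylic and allylic positions, and the step must avoid base to keep C2. Removal of the methoxymethyl group needs acid next to the o-prenylphenol. Aldehyde A4 still requires a regioselectively built ring B.
- Comparison: Alternative 2 sets C2 more securely. The chosen plan does all its oxidation (DDQ) before C2 exists, on a flavone that cannot be over-oxidised, and it does not need A4.

**Alternative 3: quinone methide cycloaddition for ring D.**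
- Cut: the CH2–CH2 bond and the O–CMe2 bond of ring D.
- Forward key step: heating the salicyl alcohol A7 with excess isobutene generates the o-quinone methide across C4'–C5', which adds the alkene to give the bromochroman A6.
- Merits: one step from a cheap gas with unambiguous regiochemistry (oxygen to the tertiary carbon). A6 is a robust aryl bromide open to many couplings. After conversion to an arylboron reagent, enantioselective conjugate arylation of a C2-unsubstituted chromone could form C2–C1' and the stereocenter at once, an end-game with better precedent than the flavone reduction of the chosen plan.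
- Weak points: the key step solves only ring D, the easiest ring. The quinone methide is formed at high temperature beside the prenyl alkene of every other molecule, which is a better 2π partner than isobutene, so oligomers are likely. The free phenol can also close onto its own prenyl group. The union with rings A and C and the stereocenter are left to further steps.
- Comparison: Alternative 3 is at least as safe in its end-game. The chosen plan builds ring B, ring D and the C3' prenyl position in one operation without any substitution on a ring B phenol, and it is shorter.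

Key step: step 10

Assumption: in step 11 the bisphosphine is written as its (S)-antipode; the sense of induction on a flavone must be checked on a model, and the antipode that delivers hydride to the Re face of C2 is the one intended.

## Route

Step 1
Reactants: 1 methyl 5-oxohexanoate
Product: 3 6,6-dimethyloxan-2-one, via hydroxy ester 2 (not isolated)
Conditions: MeMgBr (1.05 equiv), THF, −78 → 0 °C; aq. HCl; TsOH (cat.), CH2Cl2, rt
Reagents that add atoms: methylmagnesium bromide, C[Mg]Br
Why: Grignard addition is chemoselective for the ketone over the methyl ester at low temperature, and the tertiary hydroxy ester 2 lactonises readily, helped by the gem-dimethyl group.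

Step 2
Reactants: 3 6,6-dimethyloxan-2-one
Product: 4 2,2-dimethyl-3,4-dihydro-2H-pyran-6-yl diphenyl phosphate
Conditions: KN(SiMe3)2, (PhO)2P(O)Cl, HMPA, THF, −78 °C
Reagents that add atoms: diphenyl chlorophosphate, O=P(Cl)(Oc1ccccc1)Oc1ccccc1
Why: O-phosphorylation of the lactone potassium enolate gives the ketene acetal phosphate; only one α-carbon can enolise, so the double bond position is fixed.

Step 3
Reactants: 5 2,3-dibromoprop-1-ene; 6 (2-methylprop-1-en-1-yl)magnesium bromide
Product: 7 2-bromo-5-methylhexa-1,4-diene
Conditions: CuBr·SMe2 (5 mol %), THF, −20 → 0 °C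
Reagents that add atoms: none
Why: Copper-catalysed allylic substitution of the allylic bromide by the alkenyl Grignard reagent; the vinylic bromide is inert and SN2 and SN2' attack give the same product.

Step 4
Reactants: 7 2-bromo-5-methylhexa-1,4-diene; 4 2,2-dimethyl-3,4-dihydro-2H-pyran-6-yl diphenyl phosphate
Product: 10 2,2-dimethyl-6-(5-methylhexa-1,4-dien-2-yl)-3,4-dihydro-2H-pyran, via alkenyllithium 8 (not isolated), via alkenylzinc chloride 9 (not isolated)
Conditions: t-BuLi (2 equiv), Et2O, −78 °C; ZnCl2, THF, −78 → 0 °C; 4, Pd(PPh3)4 (5 mol %), THF, rt → 45 °C; Et3N-deactivated silica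
Reagents that add atoms: none
Why: Bromine–lithium exchange and transmetallation to zinc are followed by Negishi coupling, in which zerovalent palladium inserts into the C–O bond of the ketene acetal phosphate, an established electrophile class for such couplings. Both double bonds keep their positions, giving the 2-alkoxydiene.

Step 5
Reactants: 11 1-(2,4-dihydroxyphenyl)ethanone; 12 1-bromo-3-methylbut-2-ene
Product: 13 1-[2,4-dihydroxy-3-(3-methylbut-2-en-1-yl)phenyl]ethanone
Conditions: KOH (10% aq.), 0 °C → rt; chromatography
Reagents that add atoms: none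
Why: C-alkylation of a resorcinol phenoxide in water, where solvation of the oxygen favours attack through carbon; C3, flanked by both oxygens, is the most nucleophilic carbon, and the 5-prenyl isomer and O-alkylated material are removed at this cheap first stage.

Step 6
Reactants: 13 1-[2,4-dihydroxy-3-(3-methylbut-2-en-1-yl)phenyl]ethanone; 14 diethyl oxalate
Product: 16 ethyl 7-hydroxy-8-(3-methylbut-2-en-1-yl)-4-oxo-4H-chromene-2-carboxylate, via diketo ester 15 (not isolated)
Conditions: NaOEt (4 equiv), EtOH, 60 °C; aq. HCl to pH 3, 0 °C; TsOH (cat.), EtOH, 50 °C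
Reagents that add atoms: none
Why: Claisen condensation of the methyl ketone enolate with diethyl oxalate gives 15; the 2-OH then attacks the C2 ketone (6-exo-trig) and water is lost to form the chromone. Catalytic acid at moderate temperature suffices for this dehydration and spares the prenyl group next to the free 7-OH.

Step 7
Reactants: 16 ethyl 7-hydroxy-8-(3-methylbut-2-en-1-yl)-4-oxo-4H-chromene-2-carboxylate
Product: 17 ethyl 7-[(tert-butyldimethylsilyl)oxy]-8-(3-methylbut-2-en-1-yl)-4-oxo-4H-chromene-2-carboxylate
Conditions: TBSCl, imidazole, DMF, rt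
Reagents that add atoms: tert-butyldimethylsilyl chloride, CC(C)(C)[Si](C)(C)Cl
Why: Standard silylation of the only free hydroxyl; the silyl ether masks the acidic phenol for the organometallic, thermal and reductive steps and can be removed at the end without base.

Step 8
Reactants: 17 ethyl 7-[(tert-butyldimethylsilyl)oxy]-8-(3-methylbut-2-en-1-yl)-4-oxo-4H-chromene-2-carboxylate
Product: 18 7-[(tert-butyldimethylsilyl)oxy]-8-(3-methylbut-2-en-1-yl)-4-oxo-4H-chromene-2-carbaldehyde
Conditions: i-Bu2AlH (1.1 equiv), CH2Cl2, −78 °C; MeOH, then aq. potassium sodium tartrate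
Reagents that add atoms: none
Why: Partial reduction of an ester to the aldehyde; the ester on the electron-poor C2 is more electrophilic than the vinylogous-ester C4 carbonyl, and the aluminium hemiacetal, chelated by O1, should persist at −78 °C until quenched.

Step 9
Reactants: 18 7-[(tert-butyldimethylsilyl)oxy]-8-(3-methylbut-2-en-1-yl)-4-oxo-4H-chromene-2-carbaldehyde
Product: 19 7-[(tert-butyldimethylsilyl)oxy]-2-ethynyl-8-(3-methylbut-2-en-1-yl)-4H-chromen-4-one
Conditions: Me3SiCHN2, n-BuLi, THF, −78 °C; then 18, −78 → 0 °C; aq. NH4Cl
Reagents that add atoms: trimethylsilyldiazomethane, C[Si](C)(C)C=[N+]=[N-]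
Why: Colvin rearrangement: the lithiated silyldiazomethane adds to the aldehyde, Peterson elimination gives a diazoalkene, and loss of N2 with a 1,2-hydrogen shift gives the terminal alkyne. The aprotic low-temperature conditions avoid alkoxide addition to the activated alkyne and keep the aryl silyl ether.

Step 10
Reactants: 10 2,2-dimethyl-6-(5-methylhexa-1,4-dien-2-yl)-3,4-dihydro-2H-pyran; 19 7-[(tert-butyldimethylsilyl)oxy]-2-ethynyl-8-(3-methylbut-2-en-1-yl)-4H-chromen-4-one
Product: 21 7-[(tert-butyldimethylsilyl)oxy]-2-[2,2-dimethyl-8-(3-methylbut-2-en-1-yl)chroman-6-yl]-8-(3-methylbut-2-en-1-yl)-4H-chromen-4-one, via cyclohexadiene adduct 20 (not isolated)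
Conditions: 10 (1.3 equiv), BHT (cat.), PhMe, 120 °C, sealed tube; evaporate; DDQ (1.1 equiv), PhH, 0 °C → rt
Reagents that add atoms: none
Why: Proposed new method: a [4+2] cycloaddition of the 2-alkoxydiene unit of 10 (C5'=C4'–C3'=C2') with the terminal alkyne of 19, which is activated only vinylogously through C2=C3–C4=O of the chromone, followed by dehydrogenation; the closest known reaction type is the Diels–Alder reaction of 2-alkoxy- and 2-silyloxybutadienes with propiolates and ynones with DDQ aromatisation of the 1,4-cyclohexadiene adducts. The addition is expected to be concerted but asynchronous: the enol ether β-carbon C5', which has the largest HOMO coefficient, bonds to the terminal alkyne carbon, the 1,6-acceptor position with the largest LUMO coefficient, and C2' closes onto the carbon attached to chromone C2. Ring B therefore closes by cycloaddition with formation of C5'–C6' and C2'–C1', which puts C1' para to the ring D oxygen in 20. Regioselectivity is the only selectivity required; it rests on the donor oxygen at C4', which should outweigh the two alkyl groups of the diene, and on sterics, since the substituted terminus C5' meets the unsubstituted alkyne CH. Adduct 20 is a 1,4-cyclohexadiene whose doubly allylic C2'–H and C5'–H are removed by DDQ at or below room temperature, where the prenyl and chroman C–H bonds are not attacked. The stereocenter at C5' of 20 is racemic and is erased on aromatisation, so no stereocenter results. BHT and acid-free glassware protect the enol ether of 10 during heating.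

Step 11
Reactants: 21 7-[(tert-butyldimethylsilyl)oxy]-2-[2,2-dimethyl-8-(3-methylbut-2-en-1-yl)chroman-6-yl]-8-(3-methylbut-2-en-1-yl)-4H-chromen-4-one
Product: 22 (2S)-7-[(tert-butyldimethylsilyl)oxy]-2-[2,2-dimethyl-8-(3-methylbut-2-en-1-yl)chroman-6-yl]-8-(3-methylbut-2-en-1-yl)-2,3-dihydro-4H-chromen-4-one
Conditions: Cu(OAc)2 (5 mol %), (S)-DTBM-SEGPHOS (5.5 mol %), (EtO)2MeSiH (3 equiv), t-BuOH (2 equiv), PhMe, 0 °C → rt; aq. NH4F
Reagents that add atoms: none
Why: Copper hydride asymmetric conjugate reduction, a reaction type established for 2-substituted chromones: the ligated monovalent copper hydride adds hydride to C2, t-BuOH protonates the copper enolate and the silane regenerates the hydride. The C2 stereocenter is set by the chiral bisphosphine (catalyst control), with delivery to the Re face giving (S). The unactivated trisubstituted alkenes and the aryl silyl ether should not react, and the neutral medium avoids ring opening to the chalcone.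

Step 12
Reactants: 22 (2S)-7-[(tert-butyldimethylsilyl)oxy]-2-[2,2-dimethyl-8-(3-methylbut-2-en-1-yl)chroman-6-yl]-8-(3-methylbut-2-en-1-yl)-2,3-dihydro-4H-chromen-4-one
Product: 23 (2S)-2-[2,2-dimethyl-8-(3-methylbut-2-en-1-yl)chroman-6-yl]-7-hydroxy-8-(3-methylbut-2-en-1-yl)-2,3-dihydro-4H-chromen-4-one
Conditions: HF·pyridine, pyridine, THF, 0 °C → rt
Reagents that add atoms: none
Why: Fluoride cleavage of the aryl silyl ether in a pyridine-buffered medium; no free phenoxide or strong acid is present, so C2 is not epimerised through the chalcone and the o-prenylphenol does not cyclise.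

## Compound list

1 | methyl 5-oxohexanoate | CC(=O)CCCC(=O)OC | starting material
2 | methyl 5-hydroxy-5-methylhexanoate | COC(=O)CCCC(C)(C)O | intermediate (not isolated)
3 | 6,6-dimethyloxan-2-one | CC1(C)CCCC(=O)O1 | intermediate
4 | 2,2-dimethyl-3,4-dihydro-2H-pyran-6-yl diphenyl phosphate | CC1(C)CCC=C(OP(=O)(Oc2ccccc2)Oc2ccccc2)O1 | intermediate
5 | 2,3-dibromoprop-1-ene | C=C(Br)CBr | starting material
6 | (2-methylprop-1-en-1-yl)magnesium bromide | CC(C)=C[Mg]Br | starting material
7 | 2-bromo-5-methylhexa-1,4-diene | C=C(Br)CC=C(C)C | intermediate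
8 | (5-methylhexa-1,4-dien-2-yl)lithium | [Li]C(=C)CC=C(C)C | intermediate (not isolated)
9 | (5-methylhexa-1,4-dien-2-yl)zinc chloride | Cl[Zn]C(=C)CC=C(C)C | intermediate (not isolated)
10 | 2,2-dimethyl-6-(5-methylhexa-1,4-dien-2-yl)-3,4-dihydro-2H-pyran | C=C(CC=C(C)C)C1=CCCC(C)(C)O1 | intermediate
11 | 1-(2,4-dihydroxyphenyl)ethanone | CC(=O)c1ccc(O)cc1O | starting material
12 | 1-bromo-3-methylbut-2-ene | CC(C)=CCBr | starting material
13 | 1-[2,4-dihydroxy-3-(3-methylbut-2-en-1-yl)phenyl]ethanone | CC(=O)c1ccc(O)c(CC=C(C)C)c1O | intermediate
14 | diethyl oxalate | CCOC(=O)C(=O)OCC | starting material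
15 | ethyl 4-[2,4-dihydroxy-3-(3-methylbut-2-en-1-yl)phenyl]-2,4-dioxobutanoate | CCOC(=O)C(=O)CC(=O)c1ccc(O)c(CC=C(C)C)c1O | intermediate (not isolated)
16 | ethyl 7-hydroxy-8-(3-methylbut-2-en-1-yl)-4-oxo-4H-chromene-2-carboxylate | CCOC(=O)c1cc(=O)c2ccc(O)c(CC=C(C)C)c2o1 | intermediate
17 | ethyl 7-[(tert-butyldimethylsilyl)oxy]-8-(3-methylbut-2-en-1-yl)-4-oxo-4H-chromene-2-carboxylate | CCOC(=O)c1cc(=O)c2ccc(O[Si](C)(C)C(C)(C)C)c(CC=C(C)C)c2o1 | intermediate
18 | 7-[(tert-butyldimethylsilyl)oxy]-8-(3-methylbut-2-en-1-yl)-4-oxo-4H-chromene-2-carbaldehyde | O=Cc1cc(=O)c2ccc(O[Si](C)(C)C(C)(C)C)c(CC=C(C)C)c2o1 | intermediate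
19 | 7-[(tert-butyldimethylsilyl)oxy]-2-ethynyl-8-(3-methylbut-2-en-1-yl)-4H-chromen-4-one | C#Cc1cc(=O)c2ccc(O[Si](C)(C)C(C)(C)C)c(CC=C(C)C)c2o1 | intermediate
20 | 7-[(tert-butyldimethylsilyl)oxy]-2-[2,2-dimethyl-8-(3-methylbut-2-en-1-yl)-3,4,4a,7-tetrahydro-2H-chromen-6-yl]-8-(3-methylbut-2-en-1-yl)-4H-chromen-4-one (racemic at C4a) | O=c1cc(C2=CC3CCC(C)(C)OC3=C(CC=C(C)C)C2)oc2c1ccc(O[Si](C)(C)C(C)(C)C)c2CC=C(C)C | intermediate (not isolated)
21 | 7-[(tert-butyldimethylsilyl)oxy]-2-[2,2-dimethyl-8-(3-methylbut-2-en-1-yl)chroman-6-yl]-8-(3-methylbut-2-en-1-yl)-4H-chromen-4-one | O=c1cc(-c3cc(CC=C(C)C)c4OC(C)(C)CCc4c3)oc2c1ccc(O[Si](C)(C)C(C)(C)C)c2CC=C(C)C | intermediate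
22 | (2S)-7-[(tert-butyldimethylsilyl)oxy]-2-[2,2-dimethyl-8-(3-methylbut-2-en-1-yl)chroman-6-yl]-8-(3-methylbut-2-en-1-yl)-2,3-dihydro-4H-chromen-4-one | CC(C)=CCc1cc([C@@H]2CC(=O)c3ccc(O[Si](C)(C)C(C)(C)C)c(CC=C(C)C)c3O2)cc2c1OC(C)(C)CC2 | intermediate
23 | (2S)-2-[2,2-dimethyl-8-(3-methylbut-2-en-1-yl)chroman-6-yl]-7-hydroxy-8-(3-methylbut-2-en-1-yl)-2,3-dihydro-4H-chromen-4-one | CC(C)=CCc1cc([C@@H]2CC(=O)c3ccc(O)c(CC=C(C)C)c3O2)cc2c1OC(C)(C)CC2 | target

## Step count and risks

Total: 12 steps. Longest linear sequence: 8 steps (steps 5 to 12, from 11).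

**Step 10 (key step, proposed new method).**
- What may go wrong: the cycloaddition may be too slow, because the alkyne is activated only through the chromone, so that hydrolysis or oligomerisation of the enol ether diene wins. The two alkyl groups of the diene may erode the orientation imposed by the oxygen. DDQ may attack the excess diene or electron-rich positions.
- Fallback (known chemistry), from 10 and 13, returning at 21. Diene 10 is heated with methyl propiolate, a dienophile whose para-selective addition to 2-alkoxydienes is established, to give methyl 2,2-dimethyl-8-(3-methylbut-2-en-1-yl)-3,4,4a,7-tetrahydro-2H-chromene-6-carboxylate F1. DDQ aromatises this to methyl 2,2-dimethyl-8-(3-methylbut-2-en-1-yl)chromane-6-carboxylate F2. LiOH gives 2,2-dimethyl-8-(3-methylbut-2-en-1-yl)chromane-6-carboxylic acid F3, and oxalyl chloride gives 2,2-dimethyl-8-(3-methylbut-2-en-1-yl)chromane-6-carbonyl chloride F4. Acetophenone 13 is silylated at the non-chelated 4-OH (TBSCl, imidazole) to 1-[4-[(tert-butyldimethylsilyl)oxy]-2-hydroxy-3-(3-methylbut-2-en-1-yl)phenyl]ethanone F5. Its dianion (LiN(SiMe3)2, THF, −78 °C) is acylated by F4 in a Baker–Venkataraman-type condensation to 1-[4-[(tert-butyldimethylsilyl)oxy]-2-hydroxy-3-(3-methylbut-2-en-1-yl)phenyl]-3-[2,2-dimethyl-8-(3-methylbut-2-en-1-yl)chroman-6-yl]propane-1,3-dione F6. Cyclodehydration with catalytic TsOH in toluene gives 21. Ring B is still made from the diene and an alkyne; only the closure of ring C is moved behind it.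

**Step 11.**
- What may go wrong: low conversion, because C2 of the flavone is a hindered, electron-rich vinylogous ester carbon bearing a p-alkoxyaryl group; insufficient facial selectivity; or erosion of enantiopurity by ring opening of the enolate to the chalcone.
- Fallback, from 21, returning at 22. LiBH(s-Bu)3 in THF at −78 °C adds hydride 1,4 to give racemic 7-[(tert-butyldimethylsilyl)oxy]-2-[2,2-dimethyl-8-(3-methylbut-2-en-1-yl)chroman-6-yl]-8-(3-methylbut-2-en-1-yl)-2,3-dihydro-4H-chromen-4-one F7. Kinetic resolution by transfer hydrogenation (RuCl(TsDPEN)(p-cymene), HCO2H, Et3N), using the catalyst antipode that consumes the (2R)-ketone, reduces that enantiomer to (2R,4R)-7-[(tert-butyldimethylsilyl)oxy]-2-[2,2-dimethyl-8-(3-methylbut-2-en-1-yl)chroman-6-yl]-8-(3-methylbut-2-en-1-yl)chroman-4-ol F8 and leaves 22. F8 can be re-oxidised and racemised for recycling.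

**Step 9.**
- What may go wrong: the lithiated diazo reagent may add to the chromone instead of the aldehyde, or the lithium silanolate formed may cleave the aryl silyl ether or add to the activated alkyne.
- Fallback, from 18, returning at 19. Stork–Zhao olefination with Ph3P=CHI (from the iodomethylphosphonium iodide and NaN(SiMe3)2, THF, −78 °C) gives 7-[(tert-butyldimethylsilyl)oxy]-2-[(Z)-2-iodoethenyl]-8-(3-methylbut-2-en-1-yl)-4H-chromen-4-one F9. Anti-elimination of hydrogen iodide with DBU, eased by the electron-poor chromone, gives 19.

**Step 5.**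
- What may go wrong: poor regiocontrol, with alkylation at C5, at oxygen, or twice, leaving little 13 after separation.
- Fallback, from 11, returning at 13. The non-chelated 4-OH is alkylated with 3-chloro-3-methylbut-1-yne (K2CO3, KI, CuCl cat., acetone) to 1-{2-hydroxy-4-[(2-methylbut-3-yn-2-yl)oxy]phenyl}ethanone F10. Semi-hydrogenation (H2, Pd/CaCO3–Pb(OAc)2, quinoline) gives 1-{2-hydroxy-4-[(2-methylbut-3-en-2-yl)oxy]phenyl}ethanone F11. Aromatic Claisen rearrangement (PhNEt2, 130 °C) moves the group with allylic inversion to C3, the position favoured by the chelated 2-OH, and gives 13.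

**Step 4.**
- What may go wrong: decomposition of the ketene acetal phosphate before oxidative addition, proton transfer within the alkenyllithium, or hydrolysis of the product enol ether on work-up.
- Fallback, from 3 and 7, returning at 10. Alkenyllithium 8, made from 7 as in step 4, is added to lactone 3 at −78 °C to give the lactol 6,6-dimethyl-2-(5-methylhexa-1,4-dien-2-yl)oxan-2-ol F12. Dehydration with MsCl and Et3N can only occur into the ring, since the alkenyl carbon carries no hydrogen, and gives 10 without palladium.

## Further compounds

F1 | step 10 | methyl 2,2-dimethyl-8-(3-methylbut-2-en-1-yl)-3,4,4a,7-tetrahydro-2H-chromene-6-carboxylate | COC(=O)C1=CC2CCC(C)(C)OC2=C(CC=C(C)C)C1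
F2 | step 10 | methyl 2,2-dimethyl-8-(3-methylbut-2-en-1-yl)chromane-6-carboxylate | COC(=O)c1cc(CC=C(C)C)c2OC(C)(C)CCc2c1
F3 | step 10 | 2,2-dimethyl-8-(3-methylbut-2-en-1-yl)chromane-6-carboxylic acid | OC(=O)c1cc(CC=C(C)C)c2OC(C)(C)CCc2c1
F4 | step 10 | 2,2-dimethyl-8-(3-methylbut-2-en-1-yl)chromane-6-carbonyl chloride | ClC(=O)c1cc(CC=C(C)C)c2OC(C)(C)CCc2c1
F5 | step 10 | 1-[4-[(tert-butyldimethylsilyl)oxy]-2-hydroxy-3-(3-methylbut-2-en-1-yl)phenyl]ethanone | CC(=O)c1ccc(O[Si](C)(C)C(C)(C)C)c(CC=C(C)C)c1O
F6 | step 10 | 1-[4-[(tert-butyldimethylsilyl)oxy]-2-hydroxy-3-(3-methylbut-2-en-1-yl)phenyl]-3-[2,2-dimethyl-8-(3-methylbut-2-en-1-yl)chroman-6-yl]propane-1,3-dione | O=C(CC(=O)c1cc(CC=C(C)C)c2OC(C)(C)CCc2c1)c1ccc(O[Si](C)(C)C(C)(C)C)c(CC=C(C)C)c1O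
F7 | step 11 | racemic 7-[(tert-butyldimethylsilyl)oxy]-2-[2,2-dimethyl-8-(3-methylbut-2-en-1-yl)chroman-6-yl]-8-(3-methylbut-2-en-1-yl)-2,3-dihydro-4H-chromen-4-one | CC(C)=CCc1cc(C2CC(=O)c3ccc(O[Si](C)(C)C(C)(C)C)c(CC=C(C)C)c3O2)cc2c1OC(C)(C)CC2
F8 | step 11 | (2R,4R)-7-[(tert-butyldimethylsilyl)oxy]-2-[2,2-dimethyl-8-(3-methylbut-2-en-1-yl)chroman-6-yl]-8-(3-methylbut-2-en-1-yl)chroman-4-ol | CC(C)=CCc1cc([C@H]2C[C@@H](O)c3ccc(O[Si](C)(C)C(C)(C)C)c(CC=C(C)C)c3O2)cc2c1OC(C)(C)CC2
F9 | step 9 | 7-[(tert-butyldimethylsilyl)oxy]-2-[(Z)-2-iodoethenyl]-8-(3-methylbut-2-en-1-yl)-4H-chromen-4-one | I/C=C\c1cc(=O)c2ccc(O[Si](C)(C)C(C)(C)C)c(CC=C(C)C)c2o1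
F10 | step 5 | 1-{2-hydroxy-4-[(2-methylbut-3-yn-2-yl)oxy]phenyl}ethanone | CC(=O)c1ccc(OC(C)(C)C#C)cc1O
F11 | step 5 | 1-{2-hydroxy-4-[(2-methylbut-3-en-2-yl)oxy]phenyl}ethanone | CC(=O)c1ccc(OC(C)(C)C=C)cc1O
F12 | step 4 | 6,6-dimethyl-2-(5-methylhexa-1,4-dien-2-yl)oxan-2-ol | C=C(CC=C(C)C)C1(O)CCCC(C)(C)O1
A1 | alternative 1 | (2S)-4-[(tert-butyldimethylsilyl)oxy]-2-[2,2-dimethyl-8-(3-methylbut-2-en-1-yl)chroman-6-yl]-8-(3-methylbut-2-en-1-yl)chroman-7-ol | CC(C)(C)[Si](C)(C)OC1C[C@@H](c3cc(CC=C(C)C)c4OC(C)(C)CCc4c3)Oc2c1ccc(O)c2CC=C(C)C
A2 | alternative 1 | (7S)-5-[(tert-butyldimethylsilyl)oxy]-4-diazo-7-[2,2-dimethyl-8-(3-methylbut-2-en-1-yl)chroman-6-yl]-7-[(5-methylhex-4-en-1-yn-1-yl)oxy]hept-1-en-3-one | C=CC(=O)C(=[N+]=[N-])C(O[Si](C)(C)C(C)(C)C)C[C@@H](c1cc(CC=C(C)C)c2OC(C)(C)CCc2c1)OC#CCC=C(C)C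
A3 | alternative 2 | (2S)-2-[2,2-dimethyl-8-(3-methylbut-2-en-1-yl)chroman-6-yl]-7-(methoxymethoxy)-8-(3-methylbut-2-en-1-yl)-2,3,5,6-tetrahydro-4H-chromen-4-one | O=C1C[C@@H](c3cc(CC=C(C)C)c4OC(C)(C)CCc4c3)OC2=C1CCC(OCOC)=C2CC=C(C)C
A4 | alternative 2 | 2,2-dimethyl-8-(3-methylbut-2-en-1-yl)chromane-6-carbaldehyde | O=Cc1cc(CC=C(C)C)c2OC(C)(C)CCc2c1
A5 | alternative 2 | trimethyl{[3-(methoxymethoxy)-2-(3-methylbut-2-en-1-yl)-6-{1-[(trimethylsilyl)oxy]ethenyl}cyclohexa-1,5-dien-1-yl]oxy}silane | C=C(O[Si](C)(C)C)C1=C(O[Si](C)(C)C)C(CC=C(C)C)=C(OCOC)CC1
A6 | alternative 3 | 6-bromo-2,2-dimethyl-8-(3-methylbut-2-en-1-yl)chromane | Brc1cc(CC=C(C)C)c2OC(C)(C)CCc2c1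
A7 | alternative 3 | 4-bromo-2-(hydroxymethyl)-6-(3-methylbut-2-en-1-yl)phenol | OCc1cc(Br)cc(CC=C(C)C)c1O
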